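**Plan**
- Retrosynthesis: the two S–O bonds of the sulfates at O3 and O7 are cut first, with the ring B catechol masked as a diphenylmethylene ketal. Quercetin is then opened in ring C at C4–C4a and O1–C2 to phloroglucinol and a 2-benzyloxy aroylacetate. The ketoester is cut between its C2 and the ketone carbon to ethyl benzyloxyacetate and 3,4-bis(benzyloxy)benzoyl chloride.
- Forward: an enolate acylation joins the chain. Ring C then closes in a thermal melt between the two purchased aromatic rings A and B. Benzyl groups are exchanged for the catechol ketal, O3 and O7 are sulfated, and the ketal is removed by hydrogenolysis.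
- Enabling feature: ring A is a phloroglucinol unit whose three ring CH carbons are equivalent. Whichever is acylated becomes C4a, its two neighbours carry O1 and O5, and O7 lies para, so no regiocontrol is needed. The O5–H···O=C4 hydrogen bond later keeps O5 out of the sulfation.
- Stereochemistry: the target has no stereocentre. The only sp3 centre on the way (C2 of the ketoester) is racemic and becomes the sp2 carbon C3.

Key step: step 3

Remark: sulfate half-esters are drawn and counted as free acids, as in the target SMILES. In the flask they would be triethylammonium salts, and the acid form is released only at the end on a cold H+-form cation-exchange resin.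

**Step 1**
Reactants: 1 3,4-bis(benzyloxy)benzoic acid
Product: 2 3,4-bis(benzyloxy)benzoyl chloride
Conditions: (COCl)2 (1.3 equiv), DMF (cat.), CH2Cl2, 0 °C to rt; evaporate, use crude
Reagents that add atoms: oxalyl chloride, O=C(Cl)C(=O)Cl
Why: DMF-catalysed (Vilsmeier-type) acid chloride formation leaves the benzyl ethers untouched and gives only gaseous by-products, so the crude chloride can be used directly.

**Step 2**
Reactants: 3 ethyl 2-(benzyloxy)acetate; 2 3,4-bis(benzyloxy)benzoyl chloride
Product: 4 ethyl 2-(benzyloxy)-3-[3,4-bis(benzyloxy)phenyl]-3-oxopropanoate (racemic at C2)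
Conditions: 3 (2.2 equiv), LiN(i-Pr)2 (2.2 equiv), THF, −78 °C; then 2 (1.0 equiv), −78 °C; aq NH4Cl
Reagents that add atoms: none
Why: This is a crossed Claisen-type C-acylation of a preformed lithium ester enolate by an aroyl chloride, in which the second equivalent of enolate deprotonates the more acidic β-ketoester as it forms and so stops double acylation, −78 °C suppresses self-condensation and Wittig rearrangement of the α-benzyloxy enolate, and the new C2 centre is enolisable and therefore racemic.

**Step 3**
Reactants: 4 ethyl 2-(benzyloxy)-3-[3,4-bis(benzyloxy)phenyl]-3-oxopropanoate; 5 phloroglucinol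
Product: 8 3,3',4'-tri-O-benzylquercetin, via aroyl(benzyloxy)ketene 6 (not isolated), via C-acylphloroglucinol diketone 7 (not isolated)
Conditions: 5 (anhydrous, 1.5 equiv), neat melt, 240 °C, N2 stream (EtOH and H2O distilled off), 1–2 h
Reagents that add atoms: none
Why: Above about 200 °C the enol of 4 should expel ethanol through a six-membered transition state to the α-oxoketene 6, as in the thermal transesterification of β-ketoesters, and phloroglucinol captures the ketene carbon; O-acylation is reversible at this temperature because the aryl β-ketoester re-fragments to 6, whereas C-acylation at a ring carbon gives 7 and the C4–C4a bond. One of the two phenolic hydroxyls flanking the new acyl group then adds to the aryl ketone carbonyl in a 6-exo-trig closure, and loss of water forms O1–C2 and the aromatic 4-pyranone, which drains the preceding equilibria. The closest known reaction type is the Mentzer thermal chromone synthesis from phenols and β-ketoesters, which accepts 2-alkoxy ketoesters and then delivers 3-alkoxyflavones. No stereocentre is formed, and the racemic C2 of 4 becomes the sp2 carbon C3. Chromone rather than coumarin closure is required and should follow from the absence of acid, since the Pechmann mode needs a protonated ketone for attack by the ring carbon while here the only strong electrophile is the ester-derived ketene carbon; regiochemistry needs no control because the three ring carbons of 5 are equivalent, and a second annulation is held back by the excess of 5 and by the deactivating C4 carbonyl of 8.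

**Step 4**
Reactants: 8 3,3',4'-tri-O-benzylquercetin
Product: 9 quercetin
Conditions: H2 (1 atm), Pd/C (10%), THF–MeOH, rt
Reagents that add atoms: none
Why: Catalytic hydrogenolysis cleaves the three O-benzyl groups to toluene, while the tetrasubstituted C2=C3 bond of the chromone, part of a vinylogous ester, is not reduced at 1 atm and room temperature.

**Step 5**
Reactants: 9 quercetin
Product: 10 3',4'-O-(diphenylmethylene)quercetin
Conditions: Ph2CCl2 (1.5 equiv), Ph2O, 175 °C, 30 min
Reagents that add atoms: dichlorodiphenylmethane, ClC(Cl)(c1ccccc1)c1ccccc1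
Why: In this ketalisation of a catechol by a gem-dichloride only the adjacent 3'- and 4'-hydroxyls can close a five-membered 2,2-diphenyl-1,3-benzodioxole with loss of two HCl, so the 3-, 5- and 7-hydroxyls stay free, a selectivity established for quercetin itself.

**Step 6**
Reactants: 10 3',4'-O-(diphenylmethylene)quercetin
Product: 11 3',4'-O-(diphenylmethylene)quercetin 3,7-bis(hydrogen sulfate)
Conditions: SO3·NMe3 (6 equiv), Et3N, DMF, 45 °C; Sephadex LH-20
Reagents that add atoms: sulfur trioxide–trimethylamine complex, C[N+](C)(C)S(=O)(=O)[O-]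
Why: O-sulfation by an amine–SO3 complex should take the acidic O7 and the enolic O3 but not O5, whose hydrogen is held in a six-membered hydrogen bond to the C4 carbonyl, the same 3,7-pattern this triol shows in alkylation under mild base.

**Step 7**
Reactants: 11 3',4'-O-(diphenylmethylene)quercetin 3,7-bis(hydrogen sulfate)
Product: 12 quercetin 3,7-di-O-sulfate
Conditions: H2 (1 atm), Pd(OH)2/C, MeOH–THF, rt; then H+-form sulfonic acid resin, H2O, 0 °C, lyophilise
Reagents that add atoms: none
Why: Hydrogenolysis of the two doubly benzylic C–O bonds of the ketal releases the catechol and diphenylmethane under neutral conditions that aryl sulfate salts tolerate, as benzyl ethers are known to be removed from flavonoid sulfates in this way.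

**Compound list**
1 | 3,4-bis(benzyloxy)benzoic acid | O=C(O)c1ccc(OCc2ccccc2)c(OCc2ccccc2)c1 | starting material
2 | 3,4-bis(benzyloxy)benzoyl chloride | O=C(Cl)c1ccc(OCc2ccccc2)c(OCc2ccccc2)c1 | intermediate
3 | ethyl 2-(benzyloxy)acetate | CCOC(=O)COCc1ccccc1 | starting material
4 | ethyl 2-(benzyloxy)-3-[3,4-bis(benzyloxy)phenyl]-3-oxopropanoate (racemic at C2) | CCOC(=O)C(OCc1ccccc1)C(=O)c1ccc(OCc2ccccc2)c(OCc2ccccc2)c1 | intermediate
5 | phloroglucinol (benzene-1,3,5-triol) | Oc1cc(O)cc(O)c1 | starting material
6 | aroyl(benzyloxy)ketene, 2-(benzyloxy)-3-[3,4-bis(benzyloxy)phenyl]-3-oxoprop-1-en-1-one (not isolated) | O=C=C(OCc1ccccc1)C(=O)c1ccc(OCc2ccccc2)c(OCc2ccccc2)c1 | intermediate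
7 | C-acylphloroglucinol diketone, 2-(benzyloxy)-1-[3,4-bis(benzyloxy)phenyl]-3-(2,4,6-trihydroxyphenyl)propane-1,3-dione (racemic, not isolated) | O=C(c1ccc(OCc2ccccc2)c(OCc2ccccc2)c1)C(OCc1ccccc1)C(=O)c1c(O)cc(O)cc1O | intermediate
8 | 3,3',4'-tri-O-benzylquercetin, 3-(benzyloxy)-2-[3,4-bis(benzyloxy)phenyl]-5,7-dihydroxy-4H-chromen-4-one | O=c1c(OCc2ccccc2)c(-c2ccc(OCc3ccccc3)c(OCc3ccccc3)c2)oc2cc(O)cc(O)c12 | intermediate
9 | quercetin, 2-(3,4-dihydroxyphenyl)-3,5,7-trihydroxy-4H-chromen-4-one | O=c1c(O)c(-c2ccc(O)c(O)c2)oc2cc(O)cc(O)c12 | intermediate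
10 | 3',4'-O-(diphenylmethylene)quercetin, 2-(2,2-diphenyl-1,3-benzodioxol-5-yl)-3,5,7-trihydroxy-4H-chromen-4-one | O=c1c(O)c(-c2ccc3c(c2)OC(c2ccccc2)(c2ccccc2)O3)oc2cc(O)cc(O)c12 | intermediate
11 | 3',4'-O-(diphenylmethylene)quercetin 3,7-bis(hydrogen sulfate), 2-(2,2-diphenyl-1,3-benzodioxol-5-yl)-5-hydroxy-4-oxo-4H-chromene-3,7-diyl bis(hydrogen sulfate) | O=c1c(OS(=O)(=O)O)c(-c2ccc3c(c2)OC(c2ccccc2)(c2ccccc2)O3)oc2cc(OS(=O)(=O)O)cc(O)c12 | intermediate
12 | quercetin 3,7-di-O-sulfate, 2-(3,4-dihydroxyphenyl)-5-hydroxy-4-oxo-4H-chromene-3,7-diyl bis(hydrogen sulfate) | O=c1c(OS(=O)(=O)O)c(-c2ccc(O)c(O)c2)oc2cc(OS(=O)(=O)O)cc(O)c12 | target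

**Step count**
Total steps: 7. Longest linear sequence: 7 (steps 1 to 7; compounds 3 and 5 are purchased).

**Steps most likely to fail**

Step 3. In the melt the benzyl ethers, above all the α-benzyloxy group, may migrate to carbon or be lost. Coumarin closure or a second annulation may compete, and decomposition of the ketoester may outrun ketene formation. Simple loss of O-benzyl groups would be harmless, because step 4 removes them all.
The fallback is an Allan–Robinson flavonol synthesis that sets out from 5, 1 and 2 and comes back at 8. Phloroglucinol 5 would be acylated with benzyloxyacetonitrile under Houben–Hoesch conditions (ZnCl2, HCl gas, Et2O, 0 °C) to precipitate 2-(benzyloxy)-1-(2,4,6-trihydroxyphenyl)ethan-1-iminium chloride F1. Hot water would hydrolyse this to 2-(benzyloxy)-1-(2,4,6-trihydroxyphenyl)ethan-1-one F2. Acid 1 and chloride 2 (pyridine, CH2Cl2) would give 3,4-bis(benzyloxy)benzoic anhydride F3. Heating F2 with F3 and the sodium salt of 1 at 180 °C should build ring C from the other side (O1–C2 and C2–C3). The flavonol is expected largely as its 7-O-aroyl ester, 3-(benzyloxy)-2-[3,4-bis(benzyloxy)phenyl]-5-hydroxy-4-oxo-4H-chromen-7-yl 3,4-bis(benzyloxy)benzoate F4. KOH in aqueous EtOH at reflux would cleave F4 to 8.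

Step 6. Sulfation may stall at the hydrogen-bonded enolic O3 or, when forced, spill over to O5, leaving anionic mixtures that are hard to separate.
The fallback sets out from 10 and comes back at 11 through a masked, neutral sulfate. Treatment of 10 with 2,2,2-trichloroethyl chlorosulfate (Et3N, DMAP, THF, 0 °C) should give 3',4'-O-(diphenylmethylene)quercetin 3,7-bis(2,2,2-trichloroethyl sulfate) F5. This diester can be freed of mono- and tris-sulfated material on silica. Reductive unmasking with Zn dust and HCO2NH4 in MeOH at rt would then give 11.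

Step 7. Hydrogenolysis of the hindered ketal on a dianionic substrate may be slow, and prolonged exposure or the acidic resin may cause loss of sulfate.
The fallback sets out from 10 and comes back at 12, avoiding hydrogenation of a sulfated compound. It passes through the acid-stable diester 3',4'-O-(diphenylmethylene)quercetin 3,7-bis(2,2,2-trichloroethyl sulfate) F5, made as described for step 6. The ketal of F5 would be hydrolysed with TFA–H2O in CH2Cl2 at rt to quercetin 3,7-bis(2,2,2-trichloroethyl sulfate) F6. Zn dust and HCO2NH4 in MeOH would then release both sulfates to give 12.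

**Further compounds**
F1 | step 3 | 2-(benzyloxy)-1-(2,4,6-trihydroxyphenyl)ethan-1-iminium chloride | [Cl-].[NH2+]=C(COCc1ccccc1)c1c(O)cc(O)cc1O
F2 | step 3 | 2-(benzyloxy)-1-(2,4,6-trihydroxyphenyl)ethan-1-one | O=C(COCc1ccccc1)c1c(O)cc(O)cc1O
F3 | step 3 | 3,4-bis(benzyloxy)benzoic anhydride | O=C(OC(=O)c1ccc(OCc2ccccc2)c(OCc2ccccc2)c1)c1ccc(OCc2ccccc2)c(OCc2ccccc2)c1
F4 | step 3 | 3-(benzyloxy)-2-[3,4-bis(benzyloxy)phenyl]-5-hydroxy-4-oxo-4H-chromen-7-yl 3,4-bis(benzyloxy)benzoate | O=C(Oc1cc(O)c2c(c1)oc(-c1ccc(OCc3ccccc3)c(OCc3ccccc3)c1)c(OCc1ccccc1)c2=O)c1ccc(OCc2ccccc2)c(OCc2ccccc2)c1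
F5 | step 6 | 3',4'-O-(diphenylmethylene)quercetin 3,7-bis(2,2,2-trichloroethyl sulfate) | O=c1c(OS(=O)(=O)OCC(Cl)(Cl)Cl)c(-c2ccc3c(c2)OC(c2ccccc2)(c2ccccc2)O3)oc2cc(OS(=O)(=O)OCC(Cl)(Cl)Cl)cc(O)c12
F6 | step 7 | quercetin 3,7-bis(2,2,2-trichloroethyl sulfate) | O=c1c(OS(=O)(=O)OCC(Cl)(Cl)Cl)c(-c2ccc(O)c(O)c2)oc2cc(OS(=O)(=O)OCC(Cl)(Cl)Cl)cc(O)c12
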